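Take the flasks below, each with its own substrate charge under the same held gas phase, and rank them by the target they hold at 6.0 h.

the same everywhere: gas phase 4.5 mM (held)

|  | substrate | remark | time |
|---|---|---|---|
| amber | 0.30 M | run made earlier |  |
| spring | 0.12 M |  | 6.0 h |
| summer | 0.20 M |  | 6.0 h |
| winter | 0.020 M |  | 6.0 h |
| dawn | 0.064 M |  | 6.0 h |
| midnight | 0.040 M |  | 6.0 h |
| autumn | 0.030 M |  | 6.0 h |

- amber (time / h: target / %, substrate / %): 0.500: 1.6, 98.9; 1.50: 3.1, 97.1; 3.00: 6.1, 93.9; 4.00: 7.4, 91.7; 6.00: 11.2, 87.6

(scatter of a reading: 0.5 percentage points)

- the flasks by amount of target, in percent of the substrate charged, highest first, at 6.0 h (spring / summer / winter / dawn / midnight / autumn)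
- the amount of target, in percent of the substrate charged of the flask you put first, at 6.0 h
- the amount of target, in percent of the substrate charged of the flask you put last, at 6.0 h

- the numbers in the tables scatter by 0.5 percentage points (one standard deviation)
- at the start none of the gas phase is in solution

By 6.00 h, amber had lost 12.4% of its substrate, and target held 90.3% of that loss. Counting one gas per substrate, this reading is an uptake of 0.0372 M: the amber uptake, the substrate that amber consumed in that time.

Now solve two extreme flasks. In the first, gas enters at a fixed pace whatever the charge, so a flask takes up the amber uptake and the fraction lost is that uptake over its own charge, the ceiling. That gives 18.6% for summer and 186% for winter, whose charge is smaller than the uptake, so winter's ceiling is its charge. In the second, gas is never short and the rate follows the substrate (pseudo-first-order), so the fraction lost is amber's 12.4% at any charge, the floor. The real flask lies between if the rate rises with the charge but no faster than the charge. I assume that, since amber cannot separate the two.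

So the fraction lost climbs as the charge thins, and I rank by dilution: winter, the thinnest, then autumn, midnight, dawn, spring, and summer, the thickest. Taking the middle of each bracket and amber's share as target, I expect about 50.7% in winter and 14.0% in summer, though winter's bracket is wide.

The forecast says “I assume its dissolution limits the rate”. It gives midnight > dawn > autumn > spring > summer > winter, with 28% first and 10% last, so its first and last places differ from mine.

The flasks give winter > autumn > midnight > dawn > spring > summer, with 58.0% in winter and 15.5% in summer.

    gas phase ⇌ dissolved gas, rate k1*(csat - [dissolved gas]) (kL = 0.0250 min⁻¹)
    substrate + dissolved gas → target (k = 1.20 M⁻¹ min⁻¹)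
    target ⇌ isomer of the product (K = 0.810, k = 9.70 × 10⁻⁴ min⁻¹)

Winter has 32% of its substrate left, so it lost 68.0%, more than the floor. Summer has 82% left, so it lost 18.0%, just under its ceiling of 18.6%.

Readings and results stem from a simulated flask with constants of no real substance; scatter was added.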